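**Retrosynthetic overview**

1. Last step: inverse-demand oxa-[4+2] cycloaddition of an o-quinone methide (from 2,4-diformylphloroglucinol + PhCHO) onto the exocyclic C=CH2 of a bicyclic cadinane-type diene. It closes the pyran ring and creates the spiro and benzylic centres.
2. Diene ⇐ Wittig methylenation of a bicyclic enone; enone (ring B) ⇐ kinetic intramolecular aldol/E1cB of a 1,5-diketone.
3. 1,5-Diketone ⇐ ozonolysis of an alkylated dimethylhydrazone ⇐ axial azaenolate alkylation of (−)-menthone dimethylhydrazone. A base-equilibrated Robinson annulation is avoided because it would give the other ring-fusion epimer (chain trans to the methyl).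
4. Stereocentres: CH–iPr and CH–Me are bought in (−)-menthone; the ring-fusion CH is set by the alkylation; spiro C–O and CHPh are set in the cycloaddition under control of the terpene framework.
5. Ring order: ring A (bought) → ring B (annulation) → dihydropyran ring (cycloaddition); both arene rings are bought.

Assumption: (−)-menthone of high diastereomeric purity and 2,4-diformylphloroglucinol are bought as such.

**Route**

Step 1
Reactants: 1 (−)-menthone; 2 N,N-dimethylhydrazine
Product: 3 (E)-1,1-dimethyl-2-[(2S,5R)-5-methyl-2-(propan-2-yl)cyclohexylidene]hydrazine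
Conditions: Me2NNH2 (neat, 6 equiv), 4 Å molecular sieves, 65 °C (sealed tube), 48 h, no acid
Reagents that add atoms: N,N-dimethylhydrazine, CN(C)N
Why: Hydrazone condensation at the only carbonyl under acid-free conditions, so the enolisable iPr-bearing α-centre is not epimerised, the NMe2 group settles anti to the more substituted α-carbon and no new stereocentre is formed.

Step 2
Reactants: 3 menthone dimethylhydrazone; 4 4-bromo-2-methylbut-1-ene
Product: 6 1,1-dimethyl-2-[(2R,3R,6S)-3-methyl-2-(3-methylbut-3-en-1-yl)-6-(propan-2-yl)cyclohexylidene]hydrazine, via lithium azaenolate 5 (not isolated)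
Conditions: LiN(iPr)2 (1.1 equiv), THF, 0 °C, 3 h; then 4 (1.3 equiv), −78 °C → 0 °C
Reagents that add atoms: 4-bromo-2-methylbut-1-ene, C=C(C)CCBr
Why: Corey–Enders azaenolate alkylation (SN2) in which the base removes a proton from the less substituted α-CH2, the NMe2 group lies syn to the carbanionic carbon so the isopropyl stays equatorial, and the bromide is attacked along the axial trajectory (the new substituent syn to NMe2 must be axial to avoid allylic 1,3-strain), which places the chain cis to the equatorial ring methyl and trans to the isopropyl (new centre R).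

Step 3
Reactants: 6 alkylated dimethylhydrazone
Product: 8 (2R,3R,6S)-3-methyl-2-(3-oxobutyl)-6-(propan-2-yl)cyclohexan-1-one, via keto ozonide 7 (not isolated)
Conditions: O3, CH2Cl2, −78 °C; N2 purge; then Me2S (5 equiv), −78 °C → rt
Reagents that add atoms: ozone, [O-][O+]=O
Why: Ozonolysis cleaves the electron-rich C=N back to the ring ketone and the 1,1-disubstituted alkene (through the ozonide, reduced by Me2S) to the methyl ketone under cold neutral conditions, so the epimerisable axial α-centre from step 2 is preserved and no new stereocentre is formed.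

Step 4
Reactants: 8 1,5-diketone
Product: 12 (4aR,5R,8S)-5-methyl-8-(propan-2-yl)-4,4a,5,6,7,8-hexahydronaphthalen-2(3H)-one, via lithium enolate 9 (not isolated), via lithium aldolate 10 (not isolated), via keto acetate 11 (not isolated)
Conditions: LiN(SiMe3)2 (1.05 equiv), THF (0.02 M), −78 °C → −20 °C; then Ac2O (3 equiv), −20 → 0 °C; then DBU (4 equiv), rt, 6 h
Reagents that add atoms: none
Why: Kinetic intramolecular aldol addition followed by acetylation and E1cB elimination, in which the base deprotonates only the unhindered methyl ketone CH3, the enolate closes ring B onto the ring ketone, and DBU expels acetate towards the only acidic α-CH2, so the ring-fusion CH is never enolised and the transient carbinol centre is erased.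

Step 5
Reactants: 12 bicyclic enone
Product: 13 (1S,4R,4aR)-4-methyl-7-methylidene-1-(propan-2-yl)-1,2,3,4,4a,5,6,7-octahydronaphthalene
Conditions: Ph3PCH3Br (1.5 equiv), KOtBu (1.4 equiv), THF, 0 °C, 30 min; then 12, 0 °C → rt, 1 h
Reagents that add atoms: methyltriphenylphosphonium bromide, C[P+](c1ccccc1)(c1ccccc1)c1ccccc1.[Br-]
Why: Wittig methylenation of the unhindered enone carbonyl with a slight deficit of base gives the conjugated exocyclic diene without touching the γ ring-fusion centre, and no new stereocentre is formed.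

Step 6
Reactants: 13 diene; 14 2,4-diformylphloroglucinol; 15 benzaldehyde
Product: 17 Guajadial C, via o-quinone methide 16 (not isolated)
Conditions: 14 (1.2 equiv), 15 (3 equiv), ethylenediammonium diacetate (20 mol %), MeCN, 70 °C, 12 h, N2, dark; chromatography/HPLC
Reagents that add atoms: 2,4,6-trihydroxybenzene-1,3-dicarbaldehyde, O=Cc1c(O)cc(O)c(C=O)c1O; benzaldehyde, O=Cc1ccccc1
Why: Knoevenagel condensation of 14 with benzaldehyde gives o-quinone methide 16, which is trapped in an inverse-electron-demand hetero-Diels–Alder reaction by the exocyclic methylene of 13 (CH2 terminus to the benzylic carbon, O to the tertiary allylic carbon), where addition to the face of ring B opposite the axial isopropyl group and the ring-fusion H sets the spiro centre (S) and the endo placement of the ring vinyl unit under the (E)-quinone methide sets the benzylic centre (R), minor diastereomers being removed by chromatography.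

**Compound list**

1 | (−)-menthone, (2S,5R)-5-methyl-2-(propan-2-yl)cyclohexan-1-one | CC(C)[C@@H]1CC[C@@H](C)CC1=O | starting material
2 | N,N-dimethylhydrazine | CN(C)N | starting material
3 | (E)-1,1-dimethyl-2-[(2S,5R)-5-methyl-2-(propan-2-yl)cyclohexylidene]hydrazine | CC(C)[C@@H]1CC[C@@H](C)C/C1=N\N(C)C | intermediate
4 | 4-bromo-2-methylbut-1-ene | C=C(C)CCBr | starting material
5 | lithium azaenolate of 3 (C=C towards the CH2 α-carbon) | CC(C)[C@@H]1CC[C@@H](C)C=C1N([Li])N(C)C | intermediate
6 | 1,1-dimethyl-2-[(2R,3R,6S)-3-methyl-2-(3-methylbut-3-en-1-yl)-6-(propan-2-yl)cyclohexylidene]hydrazine (chain cis to ring methyl; NMe2 syn to C-2) | CC(C)[C@@H]1CC[C@@H](C)[C@@H](CCC(C)=C)/C1=N\N(C)C | intermediate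
7 | keto ozonide: (2R,3R,6S)-3-methyl-2-[2-(3-methyl-1,2,4-trioxolan-3-yl)ethyl]-6-(propan-2-yl)cyclohexan-1-one (both epimers at the trioxolane carbon) | CC(C)[C@@H]1CC[C@@H](C)[C@@H](CCC2(C)OCOO2)C1=O | intermediate
8 | (2R,3R,6S)-3-methyl-2-(3-oxobutyl)-6-(propan-2-yl)cyclohexan-1-one | CC(C)[C@@H]1CC[C@@H](C)[C@@H](CCC(C)=O)C1=O | intermediate
9 | lithium enolate of the methyl ketone of 8 | CC(C)[C@@H]1CC[C@@H](C)[C@@H](CCC(=C)O[Li])C1=O | intermediate
10 | lithium alkoxide of (4aR,5R,8S,8aR)-8a-hydroxy-5-methyl-8-(propan-2-yl)octahydronaphthalen-2(1H)-one (cis-fused epimer drawn; this centre is erased in the elimination) | CC(C)[C@@H]1CC[C@@H](C)[C@H]2CCC(=O)C[C@@]12O[Li] | intermediate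
11 | (4aR,5R,8S,8aR)-8a-acetoxy-5-methyl-8-(propan-2-yl)octahydronaphthalen-2(1H)-one | CC(C)[C@@H]1CC[C@@H](C)[C@H]2CCC(=O)C[C@@]12OC(C)=O | intermediate
12 | (4aR,5R,8S)-5-methyl-8-(propan-2-yl)-4,4a,5,6,7,8-hexahydronaphthalen-2(3H)-one | CC(C)[C@@H]1CC[C@@H](C)[C@H]2CCC(=O)C=C12 | intermediate
13 | (1S,4R,4aR)-4-methyl-7-methylidene-1-(propan-2-yl)-1,2,3,4,4a,5,6,7-octahydronaphthalene | CC(C)[C@@H]1CC[C@@H](C)[C@H]2CCC(=C)C=C12 | intermediate
14 | 2,4-diformylphloroglucinol, 2,4,6-trihydroxybenzene-1,3-dicarbaldehyde | O=Cc1c(O)cc(O)c(C=O)c1O | starting material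
15 | benzaldehyde | O=Cc1ccccc1 | starting material
16 | o-quinone methide, (5E)-5-benzylidene-2,4-dihydroxy-6-oxocyclohexa-1,3-diene-1,3-dicarbaldehyde | O=CC1=C(O)C(C=O)=C(O)/C(=C\c2ccccc2)C1=O | intermediate
17 | Guajadial C (spiro C–O centre S; benzylic CH R; ring-fusion CH R; CH–Me R; CH–iPr S) | CC(C)[C@@H]1CC[C@@H](C)[C@H]2CC[C@@]3(C=C12)C[C@H](c1ccccc1)c1c(O)c(C=O)c(O)c(C=O)c1O3 | target

**Step count and risks**

Total steps: 6. Longest linear sequence: 6 steps (1 → 17).

Three steps most likely to fail:

Step 2 (configuration of the ring-fusion carbon). The axial alkylation has to override the usual preference of cyclohexanone enolates to alkylate trans to a neighbouring methyl, and the selectivity for this substrate is a prediction, not a measured value. Fallback, setting out from 1 and coming back at 8: form the C–H bond of this centre last instead of its C–C bond. LiN(iPr)2 and (2-methyl-1,3-dioxolan-2-yl)acetaldehyde convert 1 into the aldol adduct (3R,6S)-2-[1-hydroxy-2-(2-methyl-1,3-dioxolan-2-yl)ethyl]-3-methyl-6-(propan-2-yl)cyclohexan-1-one F1. MsCl/Et3N followed by DBU dehydrates it to the exocyclic enone (2E,3R,6S)-3-methyl-2-[2-(2-methyl-1,3-dioxolan-2-yl)ethylidene]-6-(propan-2-yl)cyclohexan-1-one F2. Conjugate reduction with K[BH(sBu)3] at −78 °C gives a tetrasubstituted enolate in which allylic strain holds the neighbouring methyl pseudo-axial. Protonation (aqueous NH4Cl, −78 °C) anti to that methyl gives the keto ketal (2R,3R,6S)-3-methyl-2-[2-(2-methyl-1,3-dioxolan-2-yl)ethyl]-6-(propan-2-yl)cyclohexan-1-one F3 with the chain cis to the methyl. Pyridinium p-toluenesulfonate in wet acetone then unmasks the methyl ketone to give 8.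

Step 4 (ring B closure). The hindered 2,6-disubstituted ring ketone may resist aldol addition, the aldolate may revert, or the α-centre may erode. Fallback, setting out from 6 and coming back at 13 (8, 12 and the Wittig step are bypassed): avoid enolate chemistry altogether. CuCl2 in THF/pH 7 phosphate buffer hydrolyses 6 to the keto alkene (2R,3R,6S)-3-methyl-2-(3-methylbut-3-en-1-yl)-6-(propan-2-yl)cyclohexan-1-one F4. Me2AlCl in CH2Cl2 (−78 → 0 °C) triggers a type-2 intramolecular carbonyl-ene reaction that closes ring B with the exocyclic methylene already in place, giving the tertiary alcohol (1S,4R,4aR,8aR)-4-methyl-7-methylidene-1-(propan-2-yl)octahydronaphthalen-8a(1H)-ol F5. Syn-dehydration with the Burgess reagent (MeO2C–N(−)–SO2–N(+)Et3, benzene, 50 °C) towards the allylic CH2 gives 13. The regiochemistry of this dehydration is the weak point of the fallback.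

Step 6 (cycloaddition). Up to four diastereomers can form, and the acid-sensitive exocyclic diene can isomerise under Knoevenagel conditions. Fallback, setting out from 14 (with 15) and coming back at 17: separate quinone methide generation from the cycloaddition. Morpholine, 14 and 15 (EtOH, rt) give the Mannich base 2,4,6-trihydroxy-5-[morpholin-4-yl(phenyl)methyl]benzene-1,3-dicarbaldehyde F6. Heating F6 with 13 in toluene at 90 °C expels morpholine, regenerates 16 under near-neutral conditions and gives 17. Diastereomers are still separated by HPLC.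

**Further compounds**

F1 | step 2 | (3R,6S)-2-[1-hydroxy-2-(2-methyl-1,3-dioxolan-2-yl)ethyl]-3-methyl-6-(propan-2-yl)cyclohexan-1-one (mixture at C-2 and the carbinol carbon) | CC(C)[C@@H]1CC[C@@H](C)C(C(O)CC2(C)OCCO2)C1=O
F2 | step 2 | (2E,3R,6S)-3-methyl-2-[2-(2-methyl-1,3-dioxolan-2-yl)ethylidene]-6-(propan-2-yl)cyclohexan-1-one | CC(C)[C@@H]1CC[C@@H](C)/C(=C\CC2(C)OCCO2)C1=O
F3 | step 2 | (2R,3R,6S)-3-methyl-2-[2-(2-methyl-1,3-dioxolan-2-yl)ethyl]-6-(propan-2-yl)cyclohexan-1-one | CC(C)[C@@H]1CC[C@@H](C)[C@@H](CCC2(C)OCCO2)C1=O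
F4 | step 4 | (2R,3R,6S)-3-methyl-2-(3-methylbut-3-en-1-yl)-6-(propan-2-yl)cyclohexan-1-one | CC(C)[C@@H]1CC[C@@H](C)[C@@H](CCC(C)=C)C1=O
F5 | step 4 | (1S,4R,4aR,8aR)-4-methyl-7-methylidene-1-(propan-2-yl)octahydronaphthalen-8a(1H)-ol | CC(C)[C@@H]1CC[C@@H](C)[C@H]2CCC(=C)C[C@@]12O
F6 | step 6 | 2,4,6-trihydroxy-5-[morpholin-4-yl(phenyl)methyl]benzene-1,3-dicarbaldehyde (racemic) | O=Cc1c(O)c(C=O)c(O)c(C(c2ccccc2)N2CCOCC2)c1O
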